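**Retrosynthetic overview**

1. The last disconnection is the MOM ether on the C7 oxygen of ring B (the benzofuran); every carbon is then already in place.
2. Ring A is a resorcinol with hydroxyls on C2 and C4, C3–H between them, the propyl tether on C1 and the quaternary 1,1-dimethylallyl group on C5. Cutting C5–C6 and C3–C4 gives a β-methoxy enone (C1, C2, C3, C6 and the tether) and methyl 3,3-dimethylpent-4-enoate (C4, C5 and the ready-made quaternary carbon). In the forward sense these are joined by Michael addition–elimination, then Claisen closure.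
3. The enone is cut at the tether–C1 bond: B-alkyl Suzuki–Miyaura coupling of hydroborated 5-allyl-4-prenyl-7-(MOM-oxy)benzofuran with 3-iodo-4-methoxybut-3-en-2-one.
4. The benzofuran comes from 6-bromovanillin: iodination and Sonogashira heteroannulation add the furan ring, the formyl group becomes the allyl group, the bromine becomes the prenyl group, and the methyl ether is exchanged for MOM.
5. Ring order: the benzene ring of ring B is bought, the furan ring is closed in step 2, and ring A is closed last in step 11.

Key step: step 11

Remark: the target has no stereocentre and no stereodefined alkene, so no stereocontrol is needed; the β-methoxy enones are drawn as the expected isomer, but their geometry is lost in the addition–elimination and either isomer should serve.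

**Route**

Step 1
Reactants: 1 2-bromo-4-hydroxy-5-methoxybenzaldehyde (6-bromovanillin)
Product: 2 2-bromo-4-hydroxy-3-iodo-5-methoxybenzaldehyde
Conditions: NIS, TsOH·H2O (cat.), MeCN, 25 °C, dark
Reagents that add atoms: N-iodosuccinimide, O=C1CCC(=O)N1I
Why: Electrophilic aromatic iodination directed by the free phenol, whose para position carries the formyl group and whose other ortho position carries the methoxy group, so only C3 between the hydroxyl and the bromine can react.

Step 2
Reactants: 2 2-bromo-4-hydroxy-3-iodo-5-methoxybenzaldehyde; 3 ethynyltrimethylsilane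
Product: 6 4-bromo-7-methoxy-1-benzofuran-5-carbaldehyde, via alkynylphenol 4 (not isolated), via 2-silylbenzofuran 5 (not isolated)
Conditions: PdCl2(PPh3)2 (cat.), CuI (cat.), Et3N, DMF, 25 → 60 °C; then TBAF, THF, 25 °C
Reagents that add atoms: none
Why: Sonogashira coupling, in which zerovalent palladium inserts into the C–I bond far faster than into the C–Br bond, gives 4; CuI/amine then promotes 5-endo-dig attack of the phenoxide on the alkyne (Castro–Stephens-type heteroannulation) to 5, and fluoride protodesilylates the furan C2–Si bond.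

Step 3
Reactants: 6 4-bromo-7-methoxy-1-benzofuran-5-carbaldehyde
Product: 7 4-bromo-7-hydroxy-1-benzofuran-5-carbaldehyde
Conditions: BBr3, CH2Cl2, −78 → 0 °C; then H2O
Reagents that add atoms: none
Why: Lewis-acid ether cleavage, in which BBr3 coordinates the methoxy oxygen and bromide removes the methyl group by SN2, while the aldehyde, the aryl bromide and the electron-poor benzofuran should survive at low temperature.

Step 4
Reactants: 7 4-bromo-7-hydroxy-1-benzofuran-5-carbaldehyde
Product: 8 4-bromo-7-(methoxymethoxy)-1-benzofuran-5-carbaldehyde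
Conditions: MOMCl, i-Pr2NEt, CH2Cl2, 0 → 25 °C
Reagents that add atoms: chloromethyl methyl ether, COCCl
Why: Base-mediated O-alkylation of the phenol (MOM protection) gives an acetal that withstands the hydride, organometallic and enolate steps that follow.

Step 5
Reactants: 8 4-bromo-7-(methoxymethoxy)-1-benzofuran-5-carbaldehyde
Product: 9 [4-bromo-7-(methoxymethoxy)-1-benzofuran-5-yl]methanol
Conditions: NaBH4, MeOH/THF, 0 °C
Reagents that add atoms: none
Why: Hydride reduction of the aldehyde by NaBH4, to which the aryl bromide, the furan ring and the MOM acetal are inert.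

Step 6
Reactants: 9 [4-bromo-7-(methoxymethoxy)-1-benzofuran-5-yl]methanol
Product: 10 4-bromo-5-(bromomethyl)-7-(methoxymethoxy)-1-benzofuran
Conditions: CBr4, PPh3, CH2Cl2, 0 °C
Reagents that add atoms: carbon tetrabromide, BrC(Br)(Br)Br
Why: The Appel reaction converts the benzylic alcohol into the bromide under neutral conditions that leave the acid-labile MOM ether intact.

Step 7
Reactants: 10 4-bromo-5-(bromomethyl)-7-(methoxymethoxy)-1-benzofuran; 11 vinylmagnesium bromide
Product: 12 5-allyl-4-bromo-7-(methoxymethoxy)-1-benzofuran
Conditions: CuI (cat.), 2,2'-bipyridyl (cat.), THF, −20 → 0 °C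
Reagents that add atoms: none
Why: Copper-catalysed Kumada-type coupling of a benzylic bromide with a vinyl Grignard reagent forms the allyl group, and the aryl C–Br bond does not react under these conditions.

Step 8
Reactants: 12 5-allyl-4-bromo-7-(methoxymethoxy)-1-benzofuran; 13 1-bromo-3-methylbut-2-ene (prenyl bromide)
Product: 16 5-allyl-7-(methoxymethoxy)-4-(3-methylbut-2-enyl)-1-benzofuran, via aryllithium 14 (not isolated), via arylcopper 15 (not isolated)
Conditions: t-BuLi (2 equiv), THF, −78 °C; CuBr·SMe2, −78 °C; then 13, −78 → 0 °C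
Reagents that add atoms: none
Why: Bromine–lithium exchange with t-BuLi at −78 °C outruns deprotonation of the furan C2–H, and the derived arylcopper is alkylated by prenyl bromide at its primary carbon (SN2 allylic substitution) to give the linear prenyl group.

Step 9
Reactants: 17 (E)-4-methoxybut-3-en-2-one
Product: 18 (Z)-3-iodo-4-methoxybut-3-en-2-one
Conditions: I2, pyridine, CH2Cl2, 0 → 25 °C, dark
Reagents that add atoms: iodine, [I][I]
Why: Electrophilic α-iodination of a vinylogous ester, in which iodine attacks the nucleophilic α-carbon and pyridine removes the α-proton from the resulting oxocarbenium ion, the methoxy group ending trans to the acetyl group.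

Step 10
Reactants: 16 5-allyl-7-(methoxymethoxy)-4-(3-methylbut-2-enyl)-1-benzofuran; 18 (Z)-3-iodo-4-methoxybut-3-en-2-one
Product: 20 (E)-3-(methoxymethylidene)-6-[7-(methoxymethoxy)-4-(3-methylbut-2-enyl)-1-benzofuran-5-yl]hexan-2-one, via B-alkyl-9-BBN borane 19 (not isolated)
Conditions: 9-BBN, THF, 0 → 25 °C; then 18, PdCl2(dppf) (cat.), AsPh3 (cat.), Cs2CO3, DMF/H2O, 25 °C
Reagents that add atoms: none
Why: 9-BBN hydroborates only the monosubstituted allyl alkene, with anti-Markovnikov regiochemistry (the trisubstituted prenyl alkene and the furan are far slower), and B-alkyl Suzuki–Miyaura coupling of borane 19 with the vinyl iodide should proceed with retention of alkene geometry under mild aqueous base.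

Step 11
Reactants: 20 (E)-3-(methoxymethylidene)-6-[7-(methoxymethoxy)-4-(3-methylbut-2-enyl)-1-benzofuran-5-yl]hexan-2-one; 21 methyl 3,3-dimethylpent-4-enoate
Product: 24 4-(2-methylbut-3-en-2-yl)-6-{3-[7-(methoxymethoxy)-4-(3-methylbut-2-enyl)-1-benzofuran-5-yl]propyl}benzene-1,3-diol, via keto ester 22 (not isolated), via cyclohexenedione 23 (not isolated)
Conditions: 21 (3 equiv), LiN(i-Pr)2 (2.8 equiv), THF, −78 °C; add 20, −78 → 25 °C; then KOt-Bu (2 equiv), 50 °C; aq. NH4Cl
Reagents that add atoms: none
Why: The lithium enolate of 21 adds to the methoxy-bearing β-carbon of 20 (a kinetically formed 1,2-aldolate reverts on warming) and lithium methoxide is expelled, which forms C5–C6 and leaves the doubly activated keto ester 22 as its dienolate. Under the added KOt-Bu the alkene geometry equilibrates through that dienolate and the methyl ketone enolate acylates on the ester carbonyl (Claisen/Dieckmann-type condensation), which forms C3–C4 and closes ring A by a 6-exo-trig attack. Loss of methoxide gives cyclohexenedione 23, whose enolisation to the resorcinolate is irreversible and drains the preceding equilibria, including reversible enol-lactonisation to a 2-pyranone. The closest known reaction type is the Michael addition–elimination/Claisen benzannulation of ester enolates with β-alkoxy enones, the alkoxy-enone counterpart of the malonate/enone route to cyclohexane-1,3-diones. No stereocentre survives, because the C5 methine of 22 is racemic and becomes aromatic. The step needs conjugate rather than carbonyl addition and a single orientation; these are secured because 21 has one enolisable carbon and 20 has one electrophilic β-carbon carrying the leaving group and one enolisable methyl group, and if proton transfer from that methyl group intervenes, acylation of the resulting ketone enolate by 21 followed by closure onto the methoxymethylidene carbon leads to the same resorcinol.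

Step 12
Reactants: 24 4-(2-methylbut-3-en-2-yl)-6-{3-[7-(methoxymethoxy)-4-(3-methylbut-2-enyl)-1-benzofuran-5-yl]propyl}benzene-1,3-diol
Product: 25 4-(2-methylbut-3-en-2-yl)-6-{3-[7-hydroxy-4-(3-methylbut-2-enyl)-1-benzofuran-5-yl]propyl}benzene-1,3-diol (CNP0288359.0)
Conditions: HCl (3 M aq.), MeOH, 25 → 40 °C
Reagents that add atoms: none
Why: Acid-catalysed acetal exchange removes the MOM group under dilute conditions at which hydration or cyclisation of the prenyl and 1,1-dimethylallyl groups should be slow.

**Compound list**

1 | 2-bromo-4-hydroxy-5-methoxybenzaldehyde (6-bromovanillin) | COc1cc(C=O)c(Br)cc1O | starting material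
2 | 2-bromo-4-hydroxy-3-iodo-5-methoxybenzaldehyde | COc1cc(C=O)c(Br)c(I)c1O | intermediate
3 | ethynyltrimethylsilane | C#C[Si](C)(C)C | starting material
4 | 2-bromo-4-hydroxy-5-methoxy-3-[(trimethylsilyl)ethynyl]benzaldehyde | COc1cc(C=O)c(Br)c(C#C[Si](C)(C)C)c1O | intermediate (not isolated)
5 | 4-bromo-7-methoxy-2-(trimethylsilyl)-1-benzofuran-5-carbaldehyde | COc1cc(C=O)c(Br)c2cc([Si](C)(C)C)oc12 | intermediate (not isolated)
6 | 4-bromo-7-methoxy-1-benzofuran-5-carbaldehyde | COc1cc(C=O)c(Br)c2ccoc12 | intermediate
7 | 4-bromo-7-hydroxy-1-benzofuran-5-carbaldehyde | Oc1cc(C=O)c(Br)c2ccoc12 | intermediate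
8 | 4-bromo-7-(methoxymethoxy)-1-benzofuran-5-carbaldehyde | COCOc1cc(C=O)c(Br)c2ccoc12 | intermediate
9 | [4-bromo-7-(methoxymethoxy)-1-benzofuran-5-yl]methanol | COCOc1cc(CO)c(Br)c2ccoc12 | intermediate
10 | 4-bromo-5-(bromomethyl)-7-(methoxymethoxy)-1-benzofuran | COCOc1cc(CBr)c(Br)c2ccoc12 | intermediate
11 | vinylmagnesium bromide | C=C[Mg]Br | starting material
12 | 5-allyl-4-bromo-7-(methoxymethoxy)-1-benzofuran | C=CCc1cc(OCOC)c2occc2c1Br | intermediate
13 | 1-bromo-3-methylbut-2-ene (prenyl bromide) | CC(C)=CCBr | starting material
14 | [5-allyl-7-(methoxymethoxy)-1-benzofuran-4-yl]lithium | C=CCc1cc(OCOC)c2occc2c1[Li] | intermediate (not isolated)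
15 | [5-allyl-7-(methoxymethoxy)-1-benzofuran-4-yl]copper | C=CCc1cc(OCOC)c2occc2c1[Cu] | intermediate (not isolated)
16 | 5-allyl-7-(methoxymethoxy)-4-(3-methylbut-2-enyl)-1-benzofuran | C=CCc1cc(OCOC)c2occc2c1CC=C(C)C | intermediate
17 | (E)-4-methoxybut-3-en-2-one | CO/C=C/C(C)=O | starting material
18 | (Z)-3-iodo-4-methoxybut-3-en-2-one | CO/C=C(\I)C(C)=O | intermediate
19 | 9-{3-[7-(methoxymethoxy)-4-(3-methylbut-2-enyl)-1-benzofuran-5-yl]propyl}-9-borabicyclo[3.3.1]nonane | CC(C)=CCc1c(CCCB2C3CCCC2CCC3)cc(OCOC)c2occc12 | intermediate (not isolated)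
20 | (E)-3-(methoxymethylidene)-6-[7-(methoxymethoxy)-4-(3-methylbut-2-enyl)-1-benzofuran-5-yl]hexan-2-one | CO/C=C(\CCCc1cc(OCOC)c2occc2c1CC=C(C)C)C(C)=O | intermediate
21 | methyl 3,3-dimethylpent-4-enoate | COC(=O)CC(C)(C)C=C | starting material
22 | methyl 4-acetyl-7-[7-(methoxymethoxy)-4-(3-methylbut-2-enyl)-1-benzofuran-5-yl]-2-(2-methylbut-3-en-2-yl)hept-3-enoate (alkene isomers, racemic) | COC(=O)C(C=C(CCCc1cc(OCOC)c2occc2c1CC=C(C)C)C(C)=O)C(C)(C)C=C | intermediate (not isolated)
23 | 4-{3-[7-(methoxymethoxy)-4-(3-methylbut-2-enyl)-1-benzofuran-5-yl]propyl}-6-(2-methylbut-3-en-2-yl)cyclohex-4-ene-1,3-dione (racemic) | O=C1CC(=O)C(CCCc2cc(OCOC)c3occc3c2CC=C(C)C)=CC1C(C)(C)C=C | intermediate (not isolated)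
24 | 4-(2-methylbut-3-en-2-yl)-6-{3-[7-(methoxymethoxy)-4-(3-methylbut-2-enyl)-1-benzofuran-5-yl]propyl}benzene-1,3-diol | C=CC(C)(C)c1cc(CCCc2cc(OCOC)c3occc3c2CC=C(C)C)c(O)cc1O | intermediate
25 | 4-(2-methylbut-3-en-2-yl)-6-{3-[7-hydroxy-4-(3-methylbut-2-enyl)-1-benzofuran-5-yl]propyl}benzene-1,3-diol (CNP0288359.0) | C=CC(C)(C)c1cc(CCCc2cc(O)c3occc3c2CC=C(C)C)c(O)cc1O | target

**Step count**

Total: 12 steps. Longest linear sequence: 11 steps (steps 1–8 and 10–12, from 1); step 9 is a one-step side branch.

**Steps most likely to fail**

1. Step 11. Proton transfer from the methyl ketone of 20 to the hindered enolate of 21 may outrun conjugate addition and start self-condensation of the enone. The sequence may also stall after the addition–elimination because the dienolate of 22 resists C-acylation. The fallback forms the same two bonds in the opposite order, with the ring closure made intramolecular; it sets out from 21 and 20 and returns at 24. Saponification of 21 (LiOH, THF/H2O) should give 3,3-dimethylpent-4-enoic acid F1, which carbonyldiimidazole converts into 1-(3,3-dimethylpent-4-enoyl)imidazole F2. The lithium enolate of 20 (LiN(SiMe3)2, 2.2 equiv, THF, −78 °C; the methyl group is its only enolisable position) is C-acylated by F2 in a Claisen-type ketone acylation to give the β-diketone (E)-1-methoxy-2-{3-[7-(methoxymethoxy)-4-(3-methylbut-2-enyl)-1-benzofuran-5-yl]propyl}-7,7-dimethylnona-1,8-diene-3,5-dione F3. K2CO3 in MeOH then lets the terminal enolate carbon add to the methoxymethylidene carbon (6-endo-trig addition–elimination), and loss of methanol with aromatisation should give 24.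

2. Step 10. Aqueous carbonate may hydrolyse the vinylogous ester of 18 or 20, and transmetalation of the primary alkyl group to the hindered α-acylvinylpalladium intermediate may be slow enough for deiodination of 18 or protodeboronation to win. The fallback replaces the borane by an alkylzinc reagent under neutral, anhydrous conditions; it sets out from 16 and returns at 20. Hydroboration as in step 10 followed by oxidation (NaBO3·4H2O) should give 3-[7-(methoxymethoxy)-4-(3-methylbut-2-enyl)-1-benzofuran-5-yl]propan-1-ol F4. I2, PPh3 and imidazole convert it into 5-(3-iodopropyl)-7-(methoxymethoxy)-4-(3-methylbut-2-enyl)-1-benzofuran F5. Zinc dust with LiCl in THF inserts to give {3-[7-(methoxymethoxy)-4-(3-methylbut-2-enyl)-1-benzofuran-5-yl]propyl}zinc iodide F6, and Negishi coupling of this with 18 (PdCl2(dppf), THF, 25 °C) should give 20.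

3. Step 8. Deprotonation at furan C2 or at the benzylic–allylic CH2 may compete with or follow the bromine–lithium exchange, and the arylcopper may attack prenyl bromide at its tertiary terminus (SN2') to give the 1,1-dimethylallyl isomer. The fallback avoids the aryllithium altogether; it sets out from 12 and 13 and returns at 16. Prenyl bromide 13 with zinc dust and LiCl in THF should give (3-methylbut-2-enyl)zinc bromide F7, and a linear-selective Negishi coupling with 12 (Pd(OAc)2, CPhos, THF, 25 °C) should give 16.

**Further compounds**

F1 | step 11 | 3,3-dimethylpent-4-enoic acid | C=CC(C)(C)CC(=O)O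
F2 | step 11 | 1-(3,3-dimethylpent-4-enoyl)imidazole | C=CC(C)(C)CC(=O)n1ccnc1
F3 | step 11 | (E)-1-methoxy-2-{3-[7-(methoxymethoxy)-4-(3-methylbut-2-enyl)-1-benzofuran-5-yl]propyl}-7,7-dimethylnona-1,8-diene-3,5-dione | CO/C=C(\CCCc1cc(OCOC)c2occc2c1CC=C(C)C)C(=O)CC(=O)CC(C)(C)C=C
F4 | step 10 | 3-[7-(methoxymethoxy)-4-(3-methylbut-2-enyl)-1-benzofuran-5-yl]propan-1-ol | OCCCc1cc(OCOC)c2occc2c1CC=C(C)C
F5 | step 10 | 5-(3-iodopropyl)-7-(methoxymethoxy)-4-(3-methylbut-2-enyl)-1-benzofuran | ICCCc1cc(OCOC)c2occc2c1CC=C(C)C
F6 | step 10 | {3-[7-(methoxymethoxy)-4-(3-methylbut-2-enyl)-1-benzofuran-5-yl]propyl}zinc iodide | I[Zn]CCCc1cc(OCOC)c2occc2c1CC=C(C)C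
F7 | step 8 | (3-methylbut-2-enyl)zinc bromide | CC(C)=CC[Zn]Br
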